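The route rests on ring B of the spiroketal, numbered as in the target name (chain on C2, spiro C5, O6, methyl-bearing C7, C8, C9). The C5–O6–C7 link is read as the Baeyer–Villiger trace of a C5–C7 bond, so ring B becomes (S)-2-methylcyclobutanone and the C8–C9 ethano bridge becomes ethylene. A keteniminium–olefin [2+2] cycloaddition of ethylene with the salt from a chiral propanamide forms C7–C8 and C9–C5 in one operation and sets C7. The precursor is only N-propanoyl-trans-2,5-dimethylpyrrolidine and ethylene gas. Ring expansion to (S)-γ-valerolactone, acylation of a sulfone carrying C2–C4, spiroketalisation, cross-metathesis with an (R)-3-allylphthalide and hydrogenation complete the target.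

Key step: step 2

Remark: for the pyrrolidine auxiliary (step 2), whichever enantiomer a first run shows to give (S)-7 is meant. The sense of induction of the BINOL ligand (step 9) is assigned by analogy; should a first run show the opposite sense, the enantiomeric ligand is used and nothing else changes.

Step 1
Reactants: 1 propanoyl chloride; 2 trans-2,5-dimethylpyrrolidine
Product: 3 1-(trans-2,5-dimethylpyrrolidin-1-yl)propan-1-one
Conditions: Et3N, CH2Cl2, 0 °C → rt
Reagents that add atoms: none
Why: Schotten–Baumann-type N-acylation of a secondary amine by an acid chloride is fast and leaves the two stereocentres of the auxiliary untouched.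

Step 2
Reactants: 3 1-(trans-2,5-dimethylpyrrolidin-1-yl)propan-1-one, whose handedness is selected for the (S)-ketone; 4 ethylene
Product: 7 (2S)-2-methylcyclobutan-1-one, via keteniminium triflate 5 (not isolated), via cyclobutaniminium triflate 6 (not isolated)
Conditions: Tf2O, 2,6-di-tert-butyl-4-methylpyridine, ClCH2CH2Cl, ethylene (about 5 bar), −20 °C → 60 °C; then H2O, 0 °C → rt; cold aq KHSO4 wash
Reagents that add atoms: water, O
Why: O-triflation of amide 3 and α-deprotonation with loss of triflate give keteniminium 5; ethylene attacks its electrophilic central carbon (the future spiro carbon C5, bond C9–C5), the developing primary cation collapses onto the enamine terminus (the future C7, bond C7–C8), and hydrolysis of iminium 6 frees ketone 7. The closest known reaction type is the keteniminium–olefin [2+2] cycloaddition, which is established for ethylene with aldo-keteniminium salts (2-alkylcyclobutanones) and for C2-symmetric pyrrolidine auxiliaries. The four-membered ring closes by a stepwise, asynchronous [2+2] cycloaddition. The new stereocentre (C7 of the target) is controlled by the trans-2,5-dimethylpyrrolidine ring, which allows only one keteniminium geometry and shields one face of the CH(CH3) terminus. The step needs facial selectivity, no α-epimerisation and capture by ethylene faster than self-condensation of 5: the hindered pyridine base and the strain of the aminocyclobutene that deprotonation of 6 would require protect the stereocentre, cold aqueous hydrolysis that keeps the liberated amine protonated does the same for 7, and ethylene pressure with slow generation of 5 favours cycloaddition.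

Step 3
Reactants: 7 (2S)-2-methylcyclobutan-1-one
Product: 8 (5S)-5-methyloxolan-2-one
Conditions: mCPBA, NaHCO3, ClCH2CH2Cl, 0 °C → rt (the dried solution of volatile 7 from step 2 is used directly)
Reagents that add atoms: meta-chloroperbenzoic acid, O=C(OO)c1cccc(Cl)c1
Why: Baeyer–Villiger oxidation of the strained cyclobutanone is fast, the secondary carbon migrates in the Criegee intermediate in preference to the CH2 group, and it migrates with retention, so (S)-C2 of 7 becomes (S)-C5 of lactone 8 (C7 of the target).

Step 4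
Reactants: 9 (2S)-2-(chloromethyl)oxirane; 10 but-3-en-1-ylmagnesium bromide
Product: 12 (2S)-2-(pent-4-en-1-yl)oxirane, via chlorohydrin 11 (not isolated)
Conditions: CuI (10 mol %), THF, −40 °C; then aq NaOH, rt
Reagents that add atoms: none
Why: Copper-catalysed Grignard opening of the epoxide at its CH2 carbon followed by base-induced ring closure of chlorohydrin 11 never touches the C–O stereocentre of 9, which becomes the (S)-carbinol carbon C2 of the target.

Step 5
Reactants: 12 (2S)-2-(pent-4-en-1-yl)oxirane; 13 methyl phenyl sulfone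
Product: 16 triethyl{[(3S)-1-(phenylsulfonyl)oct-7-en-3-yl]oxy}silane, via lithiated sulfone 14 (not isolated), via lithium alkoxide 15 (not isolated)
Conditions: n-BuLi, THF–DMPU, −78 °C → rt; then Et3SiCl, 0 °C
Reagents that add atoms: chlorotriethylsilane, CC[Si](Cl)(CC)CC
Why: SN2 opening of the terminal epoxide at its CH2 carbon by sulfonyl carbanion 14 leaves the stereocentre untouched, and silylation of alkoxide 15 in the same flask protects the oxygen for the next step.

Step 6
Reactants: 16 triethyl{[(3S)-1-(phenylsulfonyl)oct-7-en-3-yl]oxy}silane; 8 (5S)-5-methyloxolan-2-one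
Product: 18 (2S,8S)-2-hydroxy-6-(phenylsulfonyl)-8-[(triethylsilyl)oxy]tridec-12-en-5-one, via dilithio sulfone 17 (not isolated)
Conditions: n-BuLi (2.1 equiv), THF, −78 → 0 °C; then 8, −78 °C; aq NH4Cl
Reagents that add atoms: none
Why: C-acylation of a gem-dilithiated sulfone by a lactone (Claisen-type condensation) should stop at the ketone because the product is held as its enolate, neither carbinol stereocentre takes part, and the C6 epimers (in equilibrium with the five-membered lactol) are of no consequence.

Step 7
Reactants: 18 (2S,8S)-2-hydroxy-6-(phenylsulfonyl)-8-[(triethylsilyl)oxy]tridec-12-en-5-one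
Product: 21 (2S,5R,7S)-2-methyl-7-(pent-4-en-1-yl)-1,6-dioxaspiro[4.4]nonane, via hydroxy ketone 19 (not isolated), via dihydroxy ketone 20 (not isolated)
Conditions: SmI2, THF–MeOH, −78 °C; then 1 M HCl, THF, rt; chromatography on Et3N-deactivated silica; the (5S) spiro epimer is re-equilibrated (camphorsulfonic acid, CH2Cl2, rt) and separated again
Reagents that add atoms: none
Why: SmI2 cleaves the C–S bond next to the ketone (reductive desulfonylation of a β-keto sulfone), acid then removes the silyl group and closes both rings of 20 by thermodynamic spiroketalisation without touching the carbinol centres, and the spiro centre C5 is set under equilibrium, where 21 is expected in an amount comparable to its (5S) spiro epimer, so that 21 is taken on after chromatographic separation and the epimer is recycled through the same acid equilibrium.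

Step 8
Reactants: 22 3,5-dimethoxybenzaldehyde
Product: 23 2-bromo-3,5-dimethoxybenzaldehyde
Conditions: NBS, MeCN, rt
Reagents that add atoms: N-bromosuccinimide, O=C1CCC(=O)N1Br
Why: Electrophilic aromatic bromination should go to C2, which is ortho and para to the two methoxy groups, as is usual for this aldehyde.

Step 9
Reactants: 23 2-bromo-3,5-dimethoxybenzaldehyde; 24 allyltributylstannane
Product: 25 (1R)-1-(2-bromo-3,5-dimethoxyphenyl)but-3-en-1-ol
Conditions: (R)-BINOL (20 mol %), Ti(OiPr)4 (10 mol %), 4 Å molecular sieves, CH2Cl2, −20 °C; aq NaHCO3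
Reagents that add atoms: none
Why: In the Keck asymmetric allylation the (R)-BINOL–titanium Lewis acid activates the aldehyde and differentiates its faces, so that allyl transfer from tin should give the (R)-carbinol, as with benzaldehyde.

Step 10
Reactants: 25 (1R)-1-(2-bromo-3,5-dimethoxyphenyl)but-3-en-1-ol
Product: 28 (3R)-5,7-dimethoxy-3-(prop-2-en-1-yl)-2-benzofuran-1(3H)-one, via dilithio species 26 (not isolated), via hydroxy acid 27 (not isolated)
Conditions: n-BuLi (2.2 equiv), THF, −78 °C; CO2; then 2 M HCl, rt
Reagents that add atoms: carbon dioxide, O=C=O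
Why: Bromine–lithium exchange on the lithium alkoxide gives aryllithium 26, CO2 carboxylates it, and acidification closes the five-membered lactone (phthalide synthesis by halogen–metal exchange and carboxylation) without touching the benzylic C–O stereocentre, which has only meta-methoxy groups and should not ionise.

Step 11
Reactants: 21 (2S,5R,7S)-2-methyl-7-(pent-4-en-1-yl)-1,6-dioxaspiro[4.4]nonane; 28 (3R)-5,7-dimethoxy-3-(prop-2-en-1-yl)-2-benzofuran-1(3H)-one
Product: 29 (3R)-5,7-dimethoxy-3-{6-[(2S,5R,7S)-7-methyl-1,6-dioxaspiro[4.4]nonan-2-yl]hex-2-en-1-yl}-2-benzofuran-1(3H)-one (E/Z mixture)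
Conditions: second-generation Grubbs catalyst RuCl2(=CHPh)(PCy3)(H2IMes) (5 mol %), 28 (2.5 equiv), CH2Cl2, 40 °C
Reagents that add atoms: none
Why: Olefin cross-metathesis of two unhindered terminal alkenes with loss of ethylene is pushed towards the cross-product by an excess of the shorter-made partner 28, the double-bond geometry is irrelevant, and no stereocentre is touched.

Step 12
Reactants: 29 (3R)-5,7-dimethoxy-3-{6-[(2S,5R,7S)-7-methyl-1,6-dioxaspiro[4.4]nonan-2-yl]hex-2-en-1-yl}-2-benzofuran-1(3H)-one
Product: 30 (3R)-5,7-dimethoxy-3-{6-[(2S,5R,7S)-7-methyl-1,6-dioxaspiro[4.4]nonan-2-yl]hexyl}-2-benzofuran-1(3H)-one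
Conditions: H2 (1 atm), platinum on carbon (5% Pt/C), EtOAc, rt
Reagents that add atoms: none
Why: Heterogeneous catalytic hydrogenation saturates the isolated disubstituted alkene under neutral conditions that should leave the phthalide C–O bond and the acid-sensitive spiroketal alone.

Compound list
1 | propanoyl chloride | CCC(Cl)=O | starting material
2 | trans-2,5-dimethylpyrrolidine (one enantiomer; configuration of the auxiliary not encoded in the SMILES of 2, 3, 5 and 6) | CC1CCC(C)N1 | starting material
3 | 1-(trans-2,5-dimethylpyrrolidin-1-yl)propan-1-one | CCC(=O)N1C(C)CCC1C | intermediate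
4 | ethylene | C=C | starting material
5 | trans-2,5-dimethyl-1-(prop-1-en-1-ylidene)pyrrolidin-1-ium triflate (keteniminium salt) | CC=C=[N+]1C(C)CCC1C.[O-]S(=O)(=O)C(F)(F)F | intermediate
6 | trans-2,5-dimethyl-1-[(2S)-2-methylcyclobutylidene]pyrrolidin-1-ium triflate | C[C@H]1CCC1=[N+]2C(C)CCC2C.[O-]S(=O)(=O)C(F)(F)F | intermediate
7 | (2S)-2-methylcyclobutan-1-one | C[C@H]1CCC1=O | intermediate
8 | (5S)-5-methyloxolan-2-one, (S)-γ-valerolactone | C[C@H]1CCC(=O)O1 | intermediate
9 | (2S)-2-(chloromethyl)oxirane, (S)-epichlorohydrin | ClC[C@@H]1CO1 | starting material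
10 | but-3-en-1-ylmagnesium bromide | C=CCC[Mg]Br | starting material
11 | (2S)-1-chlorohept-6-en-2-ol | C=CCCC[C@H](O)CCl | intermediate
12 | (2S)-2-(pent-4-en-1-yl)oxirane | C=CCCC[C@H]1CO1 | intermediate
13 | methyl phenyl sulfone | CS(=O)(=O)c1ccccc1 | starting material
14 | [(phenylsulfonyl)methyl]lithium | [Li]CS(=O)(=O)c1ccccc1 | intermediate
15 | lithium (3S)-1-(phenylsulfonyl)oct-7-en-3-olate | C=CCCC[C@@H](CCS(=O)(=O)c1ccccc1)[O-].[Li+] | intermediate
16 | triethyl{[(3S)-1-(phenylsulfonyl)oct-7-en-3-yl]oxy}silane | C=CCCC[C@@H](CCS(=O)(=O)c1ccccc1)O[Si](CC)(CC)CC | intermediate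
17 | 1,1-dilithio derivative of 16 | C=CCCC[C@@H](CC([Li])([Li])S(=O)(=O)c1ccccc1)O[Si](CC)(CC)CC | intermediate
18 | (2S,8S)-2-hydroxy-6-(phenylsulfonyl)-8-[(triethylsilyl)oxy]tridec-12-en-5-one (C6 epimers) | C[C@H](O)CCC(=O)C(C[C@H](CCCC=C)O[Si](CC)(CC)CC)S(=O)(=O)c1ccccc1 | intermediate
19 | (2S,8S)-2-hydroxy-8-[(triethylsilyl)oxy]tridec-12-en-5-one | C[C@H](O)CCC(=O)CC[C@H](CCCC=C)O[Si](CC)(CC)CC | intermediate
20 | (2S,8S)-2,8-dihydroxytridec-12-en-5-one | C[C@H](O)CCC(=O)CC[C@H](CCCC=C)O | intermediate
21 | (2S,5R,7S)-2-methyl-7-(pent-4-en-1-yl)-1,6-dioxaspiro[4.4]nonane | C=CCCC[C@H]1CC[C@@]2(CC[C@H](C)O2)O1 | intermediate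
22 | 3,5-dimethoxybenzaldehyde | COc1cc(OC)cc(C=O)c1 | starting material
23 | 2-bromo-3,5-dimethoxybenzaldehyde | COc1cc(OC)c(Br)c(C=O)c1 | intermediate
24 | allyltributylstannane | C=CC[Sn](CCCC)(CCCC)CCCC | starting material
25 | (1R)-1-(2-bromo-3,5-dimethoxyphenyl)but-3-en-1-ol | C=CC[C@@H](O)c1cc(OC)cc(OC)c1Br | intermediate
26 | lithium (1R)-1-(2-lithio-3,5-dimethoxyphenyl)but-3-en-1-olate | C=CC[C@@H]([O-])c1cc(OC)cc(OC)c1[Li].[Li+] | intermediate
27 | 2-[(1R)-1-hydroxybut-3-en-1-yl]-4,6-dimethoxybenzoic acid | C=CC[C@@H](O)c1cc(OC)cc(OC)c1C(=O)O | intermediate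
28 | (3R)-5,7-dimethoxy-3-(prop-2-en-1-yl)-2-benzofuran-1(3H)-one | C=CC[C@H]1OC(=O)c2c(OC)cc(OC)cc21 | intermediate
29 | (3R)-5,7-dimethoxy-3-{6-[(2S,5R,7S)-7-methyl-1,6-dioxaspiro[4.4]nonan-2-yl]hex-2-en-1-yl}-2-benzofuran-1(3H)-one (E/Z mixture) | COc1cc(OC)c2c(c1)[C@@H](CC=CCCC[C@H]1CC[C@@]3(CC[C@H](C)O3)O1)OC2=O | intermediate
30 | (3R)-5,7-dimethoxy-3-{6-[(2S,5R,7S)-7-methyl-1,6-dioxaspiro[4.4]nonan-2-yl]hexyl}-2-benzofuran-1(3H)-one | COc1cc(OC)c2c(c1)[C@@H](CCCCCC[C@H]1CC[C@@]3(CC[C@H](C)O3)O1)OC2=O | target

Total step count: 12 steps.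
Longest linear sequence: 7 steps (1, 2, 3, 6, 7, 11, 12).

Steps most likely to fail

Step 2. The risks are poor facial selectivity in the cycloaddition, α-epimerisation of iminium 6, and self-condensation of keteniminium 5 outrunning its capture by gaseous ethylene. The fallback keeps the cycloaddition but takes stereocontrol out of it; it sets out from 4 and comes back at 8. The achiral keteniminium salt from commercial N,N-dimethylpropanamide F1 is generated under the same Tf2O conditions and trapped with ethylene 4 to give racemic 2-methylcyclobutan-1-one F2. Baeyer–Villiger oxidation with mCPBA gives racemic 5-methyloxolan-2-one F3, and benzylamine opens it to racemic N-benzyl-4-hydroxypentanamide F4. Kinetic resolution with Candida antarctica lipase B and vinyl acetate in MTBE should, by the Kazlauskas rule, acylate the (R)-alcohol to (2R)-5-(benzylamino)-5-oxopentan-2-yl acetate F5 and leave (4S)-N-benzyl-4-hydroxypentanamide F6. After separation, F6 is relactonised (TsOH, 1.1 equiv, toluene, reflux) to 8.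

Step 6. The risks are enolisation of lactone 8 by the strongly basic dilithio sulfone 17 in place of C-acylation, and incomplete second lithiation of 16. The fallback replaces steps 5 to 7 by alkyne chemistry; it sets out from 8 and 12 and comes back at 21. Reduction of 8 with i-Bu2AlH (CH2Cl2, −78 °C) gives (5S)-5-methyloxolan-2-ol F7. The Ohira–Bestmann reagent (dimethyl (1-diazo-2-oxopropyl)phosphonate, K2CO3, MeOH) converts it into (2S)-hex-5-yn-2-ol F8. The dilithio derivative of F8 (n-BuLi, THF–DMPU) opens epoxide 12 to (2S,8S)-tridec-12-en-5-yne-2,8-diol F9. AuCl(PPh3)/AgOTf in CH2Cl2 then cycloisomerises F9 by double hydroalkoxylation. Five-membered closure of both hydroxyl groups converges on C5 (5-exo-dig from the C2 hydroxyl, 5-endo-dig from the C8 hydroxyl). This should give 21 together with its spiro epimer (2S,5S,7S)-2-methyl-7-(pent-4-en-1-yl)-1,6-dioxaspiro[4.4]nonane F10, from which 21 is separated as in step 7.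

Step 7. The risks are a missing thermodynamic bias at the spiro centre, co-elution of the small, UV-silent spiro epimers, and loss of volatile material on repeated recycling. The fallback moves the stereochemical problem to the end of the route; it sets out from the unseparated mixture of 21 and its spiro epimer (2S,5S,7S)-2-methyl-7-(pent-4-en-1-yl)-1,6-dioxaspiro[4.4]nonane F10 that the spiroketalisation delivers, and comes back at 30. The mixture is taken through steps 11 and 12, so that F10 gives (3R)-5,7-dimethoxy-3-{6-[(2S,5S,7S)-7-methyl-1,6-dioxaspiro[4.4]nonan-2-yl]hex-2-en-1-yl}-2-benzofuran-1(3H)-one F11 and then (3R)-5,7-dimethoxy-3-{6-[(2S,5S,7S)-7-methyl-1,6-dioxaspiro[4.4]nonan-2-yl]hexyl}-2-benzofuran-1(3H)-one F12. Compounds 30 and F12 are separated by preparative HPLC on the UV-active phthalides. F12 is re-equilibrated at the spiro centre (camphorsulfonic acid, CH2Cl2, rt) and the resulting mixture is separated again.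

Further compounds
F1 | step 2 | N,N-dimethylpropanamide | CCC(=O)N(C)C
F2 | step 2 | racemic 2-methylcyclobutan-1-one | CC1CCC1=O
F3 | step 2 | racemic 5-methyloxolan-2-one | CC1CCC(=O)O1
F4 | step 2 | racemic N-benzyl-4-hydroxypentanamide | CC(O)CCC(=O)NCc1ccccc1
F5 | step 2 | (2R)-5-(benzylamino)-5-oxopentan-2-yl acetate | C[C@@H](OC(C)=O)CCC(=O)NCc1ccccc1
F6 | step 2 | (4S)-N-benzyl-4-hydroxypentanamide | C[C@H](O)CCC(=O)NCc1ccccc1
F7 | step 6 | (5S)-5-methyloxolan-2-ol | C[C@H]1CCC(O)O1
F8 | step 6 | (2S)-hex-5-yn-2-ol | C[C@H](O)CCC#C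
F9 | step 6 | (2S,8S)-tridec-12-en-5-yne-2,8-diol | C[C@H](O)CCC#CC[C@H](CCCC=C)O
F10 | step 6 | (2S,5S,7S)-2-methyl-7-(pent-4-en-1-yl)-1,6-dioxaspiro[4.4]nonane | C=CCCC[C@H]1CC[C@]2(CC[C@H](C)O2)O1
F11 | step 7 | (3R)-5,7-dimethoxy-3-{6-[(2S,5S,7S)-7-methyl-1,6-dioxaspiro[4.4]nonan-2-yl]hex-2-en-1-yl}-2-benzofuran-1(3H)-one | COc1cc(OC)c2c(c1)[C@@H](CC=CCCC[C@H]1CC[C@]3(CC[C@H](C)O3)O1)OC2=O
F12 | step 7 | (3R)-5,7-dimethoxy-3-{6-[(2S,5S,7S)-7-methyl-1,6-dioxaspiro[4.4]nonan-2-yl]hexyl}-2-benzofuran-1(3H)-one | COc1cc(OC)c2c(c1)[C@@H](CCCCCC[C@H]1CC[C@]3(CC[C@H](C)O3)O1)OC2=O
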